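## Retrosynthetic overview

1. The C7–O ester bond and the C7 quaternary centre are made together: acyloxylative dearomatisation of an alkynyl resorcylaldehyde with the free side-chain acid, steered by a chiral aryl-λ3-iodane (no metal in the stereo-determining event). The pendant phenol is unmasked last.
2. Ring order: both benzene rings are bought; ring A is the dearomatised resorcinol ring; ring B (pyran) closes last, in the same flask, by 6-endo cycloisomerisation onto the alkyne.
3. Alkynyl aldehyde: Sonogashira union of a bromo-resorcylaldehyde with silylated 2-ethynyl-3-methylphenol, then chlorination of the one free ring position.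
4. Side-chain acid: Wittig olefination of (S)-2-methyloctanal, whose centre comes from an organocatalytic formal α-methylation of octanal.

Assumption: 5-bromo-2-methylbenzene-1,3-diol is taken as a purchasable catalogue building block.

## Route

Step 1
Reactants: 1 octanal
Product: 3 (S)-2-(1,3-benzodithiol-2-yl)octan-1-ol, via benzodithiolyl aldehyde 2 (not isolated)
Conditions: 1 (2 equiv), 1,3-benzodithiolylium tetrafluoroborate (1 equiv), (S)-5-benzyl-2,2,3-trimethylimidazolidin-4-one·PhCO2H (20 mol %), NaH2PO4 (1 equiv), MeCN/H2O 1:1, 0 °C; then NaBH4, MeOH, 0 °C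
Reagents that add atoms: 1,3-benzodithiolylium tetrafluoroborate, F[B-](F)(F)F.c1ccc2[s+]csc2c1
Why: Enamine-mediated SN1-type α-alkylation (formal organocatalytic α-methylation) in which the E-enamine of 1 with the first-generation imidazolidinone is attacked by the stabilised carbenium ion on the face away from the benzyl group, setting the (S) centre, and NaBH4 reduction in the same flask protects it from racemisation.

Step 2
Reactants: 3 (S)-2-(1,3-benzodithiol-2-yl)octan-1-ol
Product: 4 (S)-2-methyloctan-1-ol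
Conditions: Raney Ni (W-2), H2 (1 atm), EtOH, 40 °C
Reagents that add atoms: none
Why: Raney Ni hydrogenolytic desulfurisation turns the dithioacetal carbon into the methyl group without touching the stereocentre.

Step 3
Reactants: 4 (S)-2-methyloctan-1-ol
Product: 6 ethyl (2E,4S)-2,4-dimethyldec-2-enoate, via (S)-2-methyloctanal 5 (not isolated)
Conditions: TEMPO (10 mol %), PhI(OAc)2 (1.1 equiv), CH2Cl2, rt; then Ph3P=C(Me)CO2Et (1.6 equiv), 40 °C
Reagents that add atoms: ethyl 2-(triphenyl-λ5-phosphanylidene)propanoate, CCOC(=O)C(C)=P(c1ccccc1)(c1ccccc1)c1ccccc1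
Why: One-pot TEMPO oxidation and Wittig olefination with the stabilised α-methyl ylide gives the (E)-trisubstituted enoate, and the non-basic medium leaves the α-centre of aldehyde 5 intact.

Step 4
Reactants: 6 ethyl (2E,4S)-2,4-dimethyldec-2-enoate
Product: 7 (2E,4S)-2,4-dimethyldec-2-enoic acid
Conditions: LiOH·H2O (3 equiv), THF/MeOH/H2O 3:1:1, rt; then 1 M HCl
Reagents that add atoms: lithium hydroxide, [Li+].[OH-]
Why: Ester saponification, in which hydroxide at room temperature does not deprotonate the γ-position, so the allylic centre and the E geometry persist.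

Step 5
Reactants: 8 2-hydroxy-6-methylbenzaldehyde
Product: 9 2-ethynyl-3-methylphenol
Conditions: dimethyl (1-diazo-2-oxopropyl)phosphonate (1.3 equiv), K2CO3 (3 equiv), MeOH, 0 °C → rt
Reagents that add atoms: dimethyl (1-diazo-2-oxopropyl)phosphonate (Ohira–Bestmann reagent), COP(=O)(OC)C(=[N+]=[N-])C(C)=O
Why: Seyferth–Gilbert homologation with the Ohira–Bestmann reagent converts the aldehyde into the terminal alkyne under carbonate conditions that tolerate the free phenol.

Step 6
Reactants: 9 2-ethynyl-3-methylphenol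
Product: 10 (2-ethynyl-3-methylphenoxy)tri(propan-2-yl)silane
Conditions: TIPSCl (1.2 equiv), imidazole (2.5 equiv), DMF, rt
Reagents that add atoms: chlorotri(propan-2-yl)silane (TIPSCl), CC(C)[Si](Cl)(C(C)C)C(C)C
Why: Silyl ether formation masks the phenol, which would otherwise close to a benzofuran under Pd/Cu and be oxidised by the iodane in step 10.

Step 7
Reactants: 11 5-bromo-2-methylbenzene-1,3-diol
Product: 12 6-bromo-2,4-dihydroxy-3-methylbenzaldehyde
Conditions: POCl3 (1.2 equiv), DMF (1.5 equiv), MeCN, 0 °C → rt; then H2O, 50 °C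
Reagents that add atoms: N,N-dimethylformamide, CN(C)C=O; water, O
Why: Vilsmeier–Haack formylation, where the two open ring positions are equivalent by symmetry and each is ortho and para to a hydroxyl, so a single aldehyde results.

Step 8
Reactants: 12 6-bromo-2,4-dihydroxy-3-methylbenzaldehyde; 10 (2-ethynyl-3-methylphenoxy)tri(propan-2-yl)silane
Product: 13 2,4-dihydroxy-3-methyl-6-({2-methyl-6-[tri(propan-2-yl)silyloxy]phenyl}ethynyl)benzaldehyde
Conditions: Pd(PPh3)2Cl2 (5 mol %), CuI (10 mol %), Et3N (4 equiv), DMF, 60 °C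
Reagents that add atoms: none
Why: Sonogashira coupling at the C–Br bond activated by the ortho formyl group, a coupling that tolerates the free resorcinol hydroxyls.

Step 9
Reactants: 13 2,4-dihydroxy-3-methyl-6-({2-methyl-6-[tri(propan-2-yl)silyloxy]phenyl}ethynyl)benzaldehyde
Product: 14 5-chloro-2,4-dihydroxy-3-methyl-6-({2-methyl-6-[tri(propan-2-yl)silyloxy]phenyl}ethynyl)benzaldehyde
Conditions: NCS (1.05 equiv), MeCN, 0 °C → rt
Reagents that add atoms: N-chlorosuccinimide, O=C1CCC(=O)N1Cl
Why: Electrophilic aromatic chlorination at the only free position of the resorcinol ring, which lies ortho and para to the hydroxyls and is far more nucleophilic than the silyloxyarene or the alkyne.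

Step 10
Reactants: 14 5-chloro-2,4-dihydroxy-3-methyl-6-({2-methyl-6-[tri(propan-2-yl)silyloxy]phenyl}ethynyl)benzaldehyde; 7 (2E,4S)-2,4-dimethyldec-2-enoic acid
Product: 16 (7S)-5-chloro-7-methyl-3-{2-methyl-6-[tri(propan-2-yl)silyloxy]phenyl}-6,8-dioxo-7,8-dihydro-6H-isochromen-7-yl (2E,4S)-2,4-dimethyldec-2-enoate, via vinylogous acid ester 15 (not isolated)
Conditions: C2-symmetric {2,6-bis[(1-(mesitylamino)-1-oxopropan-2-yl)oxy]phenyl}-λ3-iodanediyl diacetate (1.05 equiv, in the antipode that leads to (7S)-16), 7 (2.2 equiv), PhCl, 40 °C, 20 mbar (AcOH removed); then 14 (1.0 equiv), CHCl3, −40 → −20 °C; then CuI (10 mol %), i-Pr2NEt (3 equiv), CH2Cl2, rt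
Reagents that add atoms: none
Why: Proposed new method: an enantioselective Wessely-type ortho-acyloxylative dearomatisation, in which the unchelated 4-OH of 14 exchanges onto the trivalent iodine of the C2-symmetric lactamide aryl-λ3-iodane bis(carboxylate) formed from 7, the N–H···O=C hydrogen bonds of the lactamide arms fold the reagent into a helical pocket, and the iodine-bound carboxylate is passed to the methyl-bearing ortho carbon by inner-sphere ligand coupling (seven-membered array, reductive loss of the iodoarene) on the exposed face to create the (S) quaternary centre, after which vinylogous acid 15 closes ring B by CuI-catalysed 6-endo-dig oxa-cyclisation; the closest known reactions are the racemic Wessely acetoxylation of 2-alkylphenols with PhI(OAc)2 or Pb(OAc)4, the enantioselective dearomative ortho-spirolactonisation of phenols by this iodoarene family with a tethered carboxylate, and the copper–sparteine hydroxylative dearomatisation/cycloisomerisation of alkynyl resorcylaldehydes.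

Step 11
Reactants: 16 (7S)-5-chloro-7-methyl-3-{2-methyl-6-[tri(propan-2-yl)silyloxy]phenyl}-6,8-dioxo-7,8-dihydro-6H-isochromen-7-yl (2E,4S)-2,4-dimethyldec-2-enoate
Product: 17 (7S)-5-chloro-3-(2-hydroxy-6-methylphenyl)-7-methyl-6,8-dioxo-7,8-dihydro-6H-isochromen-7-yl (2E,4S)-2,4-dimethyldec-2-enoate
Conditions: HF·pyridine, pyridine, THF, 0 °C → rt
Reagents that add atoms: none
Why: Fluoride-mediated desilylation of the aryl silyl ether under acidic, non-nucleophilic conditions that the azaphilone core, the tertiary ester and both stereocentres tolerate.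

## Compound list

1 | octanal | CCCCCCCC=O | starting material
2 | (S)-2-(1,3-benzodithiol-2-yl)octanal | CCCCCC[C@H](C1Sc2ccccc2S1)C=O | intermediate
3 | (S)-2-(1,3-benzodithiol-2-yl)octan-1-ol | CCCCCC[C@H](C1Sc2ccccc2S1)CO | intermediate
4 | (S)-2-methyloctan-1-ol | CCCCCC[C@H](C)CO | intermediate
5 | (S)-2-methyloctanal | CCCCCC[C@H](C)C=O | intermediate
6 | ethyl (2E,4S)-2,4-dimethyldec-2-enoate | CCCCCC[C@H](C)/C=C(\C)C(=O)OCC | intermediate
7 | (2E,4S)-2,4-dimethyldec-2-enoic acid | CCCCCC[C@H](C)/C=C(\C)C(=O)O | intermediate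
8 | 2-hydroxy-6-methylbenzaldehyde | Cc1cccc(O)c1C=O | starting material
9 | 2-ethynyl-3-methylphenol | C#Cc1c(C)cccc1O | intermediate
10 | (2-ethynyl-3-methylphenoxy)tri(propan-2-yl)silane | C#Cc1c(C)cccc1O[Si](C(C)C)(C(C)C)C(C)C | intermediate
11 | 5-bromo-2-methylbenzene-1,3-diol | Cc1c(O)cc(Br)cc1O | starting material
12 | 6-bromo-2,4-dihydroxy-3-methylbenzaldehyde | O=Cc1c(Br)cc(O)c(C)c1O | intermediate
13 | 2,4-dihydroxy-3-methyl-6-({2-methyl-6-[tri(propan-2-yl)silyloxy]phenyl}ethynyl)benzaldehyde | O=Cc1c(C#Cc2c(C)cccc2O[Si](C(C)C)(C(C)C)C(C)C)cc(O)c(C)c1O | intermediate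
14 | 5-chloro-2,4-dihydroxy-3-methyl-6-({2-methyl-6-[tri(propan-2-yl)silyloxy]phenyl}ethynyl)benzaldehyde | O=Cc1c(C#Cc2c(C)cccc2O[Si](C(C)C)(C(C)C)C(C)C)c(Cl)c(O)c(C)c1O | intermediate
15 | (1S)-3-chloro-5-formyl-6-hydroxy-1-methyl-4-({2-methyl-6-[tri(propan-2-yl)silyloxy]phenyl}ethynyl)-2-oxocyclohexa-3,5-dien-1-yl (2E,4S)-2,4-dimethyldec-2-enoate | CCCCCC[C@H](C)/C=C(\C)C(=O)O[C@@]1(C)C(O)=C(C=O)C(C#Cc2c(C)cccc2O[Si](C(C)C)(C(C)C)C(C)C)=C(Cl)C1=O | intermediate
16 | (7S)-5-chloro-7-methyl-3-{2-methyl-6-[tri(propan-2-yl)silyloxy]phenyl}-6,8-dioxo-7,8-dihydro-6H-isochromen-7-yl (2E,4S)-2,4-dimethyldec-2-enoate | CCCCCC[C@H](C)/C=C(\C)C(=O)O[C@@]1(C)C(=O)C2=COC(c3c(C)cccc3O[Si](C(C)C)(C(C)C)C(C)C)=CC2=C(Cl)C1=O | intermediate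
17 | (7S)-5-chloro-3-(2-hydroxy-6-methylphenyl)-7-methyl-6,8-dioxo-7,8-dihydro-6H-isochromen-7-yl (2E,4S)-2,4-dimethyldec-2-enoate | CCCCCC[C@H](C)/C=C(\C)C(=O)O[C@@]1(C)C(=O)C2=COC(c3c(C)cccc3O)=CC2=C(Cl)C1=O | target

## Step count and risks

Total steps: 11. Longest linear sequence: 6 (steps 1, 2, 3, 4, 10, 11; the alkyne arm 5, 6, 8, 9, 10, 11 is equally long).

Steps most likely to fail:

Step 10 (the proposed new reaction). The level and sense of face selection are untested. Attack at the chlorine-bearing ortho carbon or ipso to the formyl group, and 5-exo instead of 6-endo closure, are possible side paths. The C7 epimer is a diastereomer of 16 and can be removed by chromatography. One calibration run settles which enantiomer of the iodane is used. The surplus of 7 is recovered.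

The fallback uses known chemistry, sets out from 13 and 7 and comes back at 16. Compound 13 is oxidised with the monovalent copper salt [Cu(MeCN)4]PF6, (−)-sparteine and O2 (i-Pr2NEt, CH2Cl2, −78 → −10 °C) to (3S)-2,3-dihydroxy-3-methyl-6-({2-methyl-6-[tri(propan-2-yl)silyloxy]phenyl}ethynyl)-4-oxocyclohexa-1,5-diene-1-carbaldehyde F1. Stirring with KH2PO4/K2HPO4 buffer in MeCN, copper still present, cycloisomerises it to (7R)-7-hydroxy-7-methyl-3-{2-methyl-6-[tri(propan-2-yl)silyloxy]phenyl}-6H-isochromene-6,8(7H)-dione F2. The choice of (−)-sparteine for the 7R series is made from recalled precedent and should be confirmed. Acid 7 is converted with (COCl)2 and catalytic DMF into (2E,4S)-2,4-dimethyldec-2-enoyl chloride F3, which acylates the tertiary alcohol of F2 (DMAP, Et3N, CH2Cl2) to give (7R)-7-methyl-3-{2-methyl-6-[tri(propan-2-yl)silyloxy]phenyl}-6,8-dioxo-7,8-dihydro-6H-isochromen-7-yl (2E,4S)-2,4-dimethyldec-2-enoate F4. Chlorination of F4 at C5 with NCS (MeCN, rt) gives 16; the descriptor changes from R to S only because chlorine alters the priority order.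

Step 9. NCS could also touch the silyloxyarene or over-chlorinate the alkynyl aldehyde. The fallback sets out from 12 and comes back at 14: 12 is chlorinated first with SO2Cl2 (Et2O, 0 °C) at its single free ring position to give 6-bromo-5-chloro-2,4-dihydroxy-3-methylbenzaldehyde F5, which is then coupled with 10 under the conditions of step 8 (the C–Br bond reacts before C–Cl) to give 14.

Step 5. The phenoxide of the doubly ortho-substituted salicylaldehyde deactivates the carbonyl toward the diazophosphonate anion. The fallback sets out from 8 and comes back at 10: 8 is silylated first (TIPSCl, imidazole, DMF) to 2-methyl-6-[tri(propan-2-yl)silyloxy]benzaldehyde F6. Corey–Fuchs olefination (CBr4, PPh3, CH2Cl2, 0 °C) gives [2-(2,2-dibromoethenyl)-3-methylphenoxy]tri(propan-2-yl)silane F7, and n-BuLi (2.2 equiv, THF, −78 °C) followed by NH4Cl gives 10.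

Further compounds
F1 | step 10 | (3S)-2,3-dihydroxy-3-methyl-6-({2-methyl-6-[tri(propan-2-yl)silyloxy]phenyl}ethynyl)-4-oxocyclohexa-1,5-diene-1-carbaldehyde | O[C@@]1(C)C(O)=C(C=O)C(C#Cc2c(C)cccc2O[Si](C(C)C)(C(C)C)C(C)C)=CC1=O
F2 | step 10 | (7R)-7-hydroxy-7-methyl-3-{2-methyl-6-[tri(propan-2-yl)silyloxy]phenyl}-6H-isochromene-6,8(7H)-dione | O[C@@]1(C)C(=O)C2=COC(c3c(C)cccc3O[Si](C(C)C)(C(C)C)C(C)C)=CC2=CC1=O
F3 | step 10 | (2E,4S)-2,4-dimethyldec-2-enoyl chloride | CCCCCC[C@H](C)/C=C(\C)C(Cl)=O
F4 | step 10 | (7R)-7-methyl-3-{2-methyl-6-[tri(propan-2-yl)silyloxy]phenyl}-6,8-dioxo-7,8-dihydro-6H-isochromen-7-yl (2E,4S)-2,4-dimethyldec-2-enoate | CCCCCC[C@H](C)/C=C(\C)C(=O)O[C@@]1(C)C(=O)C2=COC(c3c(C)cccc3O[Si](C(C)C)(C(C)C)C(C)C)=CC2=CC1=O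
F5 | step 9 | 6-bromo-5-chloro-2,4-dihydroxy-3-methylbenzaldehyde | O=Cc1c(Br)c(Cl)c(O)c(C)c1O
F6 | step 5 | 2-methyl-6-[tri(propan-2-yl)silyloxy]benzaldehyde | Cc1cccc(O[Si](C(C)C)(C(C)C)C(C)C)c1C=O
F7 | step 5 | [2-(2,2-dibromoethenyl)-3-methylphenoxy]tri(propan-2-yl)silane | Cc1cccc(O[Si](C(C)C)(C(C)C)C(C)C)c1C=C(Br)Br
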